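**Plan**
1. Retrosynthetic cuts: (i) the bond between chromene C5 and the CH2 that is β to the ketone; (ii) the pyran C3=C4 double bond; (iii) the aryl ether bond O1–C8a; (iv) the side-chain allylic alcohol is traced back to the trisubstituted alkene of linalool.
2. Enabling feature: C5–CH2–CH2–C(=O)–aryl is a β-aryl ketone. The ketone carbon and both CH2 groups can therefore be carried as a 1-arylcyclopropanol (a temporary three-membered ring) that opens as a homoenolate onto a C5–Br bond of the benzo ring of the chromene.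
3. Forward order: Br/F/CHO/O-substituted benzene → SNAr ether with (R)-linalool → styrene → epoxide/selenoxide transposition to the E tertiary allylic alcohol → metathesis closes the pyran ring → cyclopropanol ring-opening arylation joins the resorcinol half → acetal cleavage.
4. Stereochemistry: the only stereocentre (C2, R) is the carbinol carbon of (R)-(−)-linalool. The aryl ether is made at oxygen, so none of its four bonds is ever broken. The E-alkene comes from the syn selenoxide elimination.

Key step: step 10

Assumption: (R)-(−)-linalool is taken as available in high enantiomeric purity; the oxan-2-yl (THP) acetal carbons are uncontrolled, so THP-bearing compounds are diastereomer mixtures that converge in the last step.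

**Step 1**
Reactants: 1 4-bromo-2-fluorophenol
Product: 2 2-(4-bromo-2-fluorophenoxy)oxane
Conditions: 3,4-dihydro-2H-pyran (1.5 equiv), PPTS (5 mol %), CH2Cl2, rt
Reagents that add atoms: 3,4-dihydro-2H-pyran C1=COCCC1
Why: Acid-catalysed addition of the phenol to the enol ether (tetrahydropyranylation) should give the mixed acetal, which masks the future 8-OH against bases, organometallics and oxidants and can be removed at the end with mild acid.

**Step 2**
Reactants: 2 2-(4-bromo-2-fluorophenoxy)oxane
Product: 4 6-bromo-2-fluoro-3-(oxan-2-yloxy)benzaldehyde, via aryllithium 3 (not isolated)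
Conditions: LDA (1.1 equiv), THF, −78 °C; DMF, −78 → −40 °C; aq NH4Cl
Reagents that add atoms: N,N-dimethylformamide CN(C)C=O
Why: Directed ortho-metalation should occur at the most acidic ring hydrogen, the one flanked by F and Br, at a temperature below aryne formation, and formylation with DMF then fixes the 1,2,3,4-substitution pattern of the chromene benzo ring.

**Step 3**
Reactants: 4 6-bromo-2-fluoro-3-(oxan-2-yloxy)benzaldehyde; 5 (R)-(−)-linalool
Product: 7 6-bromo-2-{[(3R)-3,7-dimethylocta-1,6-dien-3-yl]oxy}-3-(oxan-2-yloxy)benzaldehyde, via potassium linaloolate 6 (not isolated)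
Conditions: 5, KHMDS (1.05 equiv), THF, 0 °C; then 4, THF–DMF, 0 °C → rt
Reagents that add atoms: none
Why: Nucleophilic aromatic substitution (addition–elimination) of the ortho-formyl-activated fluoride, a far better SNAr leaving group than the bromide, by the tertiary alkoxide should form the O1–C8a ether at oxygen, so the carbinol stereocentre of linalool is carried over unchanged as the future C2 (R).

**Step 4**
Reactants: 7 6-bromo-2-{[(3R)-3,7-dimethylocta-1,6-dien-3-yl]oxy}-3-(oxan-2-yloxy)benzaldehyde
Product: 8 (3R)-3-[3-bromo-2-ethenyl-6-(oxan-2-yloxy)phenoxy]-3,7-dimethylocta-1,6-diene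
Conditions: Ph3PCH3Br, KOtBu, THF, 0 °C → rt
Reagents that add atoms: methyltriphenylphosphonium bromide C[P+](c1ccccc1)(c1ccccc1)c1ccccc1.[Br-]
Why: Wittig methylenation of the non-enolisable aldehyde with the unstabilised ylide should give the styrene needed for ring closure without touching the bromide, the acetal or the tertiary allyl ether.

**Step 5**
Reactants: 8 (3R)-3-[3-bromo-2-ethenyl-6-(oxan-2-yloxy)phenoxy]-3,7-dimethylocta-1,6-diene
Product: 9 2-{(3R)-3-[3-bromo-2-ethenyl-6-(oxan-2-yloxy)phenoxy]-3-methylpent-4-en-1-yl}-3,3-dimethyloxirane (both epimers at the oxirane CH)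
Conditions: mCPBA (1.05 equiv), NaHCO3, CH2Cl2, 0 °C
Reagents that add atoms: mCPBA O=C(OO)c1cccc(Cl)c1
Why: Prilezhaev epoxidation is electrophilic and should select the trisubstituted alkene over the two monosubstituted vinyl groups; the new oxirane stereocentre is uncontrolled and is erased in step 6.

**Step 6**
Reactants: 9 2-{(3R)-3-[3-bromo-2-ethenyl-6-(oxan-2-yloxy)phenoxy]-3-methylpent-4-en-1-yl}-3,3-dimethyloxirane
Product: 12 (3E,6R)-6-[3-bromo-2-ethenyl-6-(oxan-2-yloxy)phenoxy]-2,6-dimethylocta-3,7-dien-2-ol, via hydroxy selenide 10 (not isolated), via selenoxide 11 (not isolated)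
Conditions: PhSeSePh (0.6 equiv), NaBH4, EtOH, rt → reflux; then THF, 30% H2O2 (excess), 0 °C → rt
Reagents that add atoms: none
Why: In this selenide-mediated epoxide-to-allylic-alcohol transposition the selenolate should open the oxirane at its less hindered secondary carbon, and the derived selenoxide can only eliminate syn toward the CH2 (the carbinol carbon has no hydrogen), which should give the E tertiary allylic alcohol.

**Step 7**
Reactants: 12 (3E,6R)-6-[3-bromo-2-ethenyl-6-(oxan-2-yloxy)phenoxy]-2,6-dimethylocta-3,7-dien-2-ol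
Product: 13 (3E)-5-[(2R)-5-bromo-2-methyl-8-(oxan-2-yloxy)-2H-chromen-2-yl]-2-methylpent-3-en-2-ol
Conditions: (H2IMes)(PCy3)Cl2Ru=CHPh (3 mol %), CH2Cl2, 40 °C, dark
Reagents that add atoms: none
Why: Ring-closing olefin metathesis between the two terminal vinyl groups should close the six-membered pyran ring with loss of ethylene, the hindered internal E-alkene being a much poorer partner; the stereocentre is not involved.

**Step 8**
Reactants: 14 methyl 2,4-dihydroxybenzoate
Product: 15 methyl 2,4-bis(oxan-2-yloxy)benzoate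
Conditions: 3,4-dihydro-2H-pyran (5 equiv), PPTS (10 mol %), CH2Cl2, rt → 40 °C
Reagents that add atoms: 3,4-dihydro-2H-pyran C1=COCCC1
Why: Tetrahydropyranylation of both phenols (the hydrogen-bonded ortho one needs excess reagent and time) gives acetal protection that cannot migrate to a neighbouring alkoxide and tolerates the titanium and palladium chemistry that follows.

**Step 9**
Reactants: 15 methyl 2,4-bis(oxan-2-yloxy)benzoate
Product: 16 1-[2,4-bis(oxan-2-yloxy)phenyl]cyclopropan-1-ol
Conditions: EtMgBr (3 equiv), Ti(OiPr)4 (20 mol %), THF, 0 °C → rt; aq NH4Cl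
Reagents that add atoms: ethylmagnesium bromide CC[Mg]Br
Why: In the Kulinkovich cyclopropanation the titanacyclopropane formed from the Grignard reagent and catalytic titanium alkoxide should add twice to the ester carbonyl as a 1,2-dicarbanion equivalent, giving the 1-arylcyclopropanol that holds the ketone carbon and both CH2 groups of the linker.

**Step 10**
Reactants: 13 (3E)-5-[(2R)-5-bromo-2-methyl-8-(oxan-2-yloxy)-2H-chromen-2-yl]-2-methylpent-3-en-2-ol; 16 1-[2,4-bis(oxan-2-yloxy)phenyl]cyclopropan-1-ol
Product: 17 1-[2,4-bis(oxan-2-yloxy)phenyl]-3-{(2R)-2-[(2E)-4-hydroxy-4-methylpent-2-en-1-yl]-2-methyl-8-(oxan-2-yloxy)-2H-chromen-5-yl}propan-1-one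
Conditions: Pd(OAc)2 (5 mol %), XPhos (10 mol %), Cs2CO3 (2 equiv), 16 (1.3 equiv), degassed toluene, 60 °C, dark
Reagents that add atoms: none
Why: Oxidative addition of Pd(0) into the C5–Br bond of 13, exchange of bromide for the caesium cyclopropoxide of 16, strain-driven β-carbon elimination to a palladium homoenolate (aryl–Pd–CH2CH2C(=O)aryl′) and C(sp2)–C(sp3) reductive elimination should create the C5–CH2 bond and the ketone in one event. The closest known reaction type is the palladium-catalysed ring-opening cross-coupling of cyclopropanols (ketone homoenolates) with aryl bromides. No ring is closed; the temporary three-membered ring is opened, and because both CH2–C(OH) bonds of 16 are equivalent the opening has no regiochemical issue. No stereocentre is formed, and C2 is remote and untouched, the moderate temperature and exclusion of light being chosen to avoid electrocyclic opening of the pyran ring. The selectivity needed is reductive elimination over β-hydride elimination of the homoenolate (which would give the aryl vinyl ketone and debrominated chromene), which the bulky electron-rich biarylphosphine should secure; the only C–Br bond is at C5, the side-chain alcohol is tertiary and cannot be oxidised by β-hydride loss, and the ring alkene cannot insert into the neighbouring aryl–Pd bond for geometric reasons.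

**Step 11**
Reactants: 17 1-[2,4-bis(oxan-2-yloxy)phenyl]-3-{(2R)-2-[(2E)-4-hydroxy-4-methylpent-2-en-1-yl]-2-methyl-8-(oxan-2-yloxy)-2H-chromen-5-yl}propan-1-one
Product: 18 1-(2,4-dihydroxyphenyl)-3-{(2R)-8-hydroxy-2-[(2E)-4-hydroxy-4-methylpent-2-en-1-yl]-2-methyl-2H-chromen-5-yl}propan-1-one
Conditions: PPTS (0.3 equiv), MeOH, rt, dark
Reagents that add atoms: none
Why: Acid-catalysed transacetalisation of the three aryl THP acetals to methanol with pyridinium tosylate should free the three phenols under conditions too mild to ionise the tertiary allylic alcohol or the allylic C2–O1 bond of the chromene.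

**Compound list**
1 | 4-bromo-2-fluorophenol | Oc1ccc(Br)cc1F | starting material
2 | 2-(4-bromo-2-fluorophenoxy)oxane | Fc1cc(Br)ccc1OC1CCCCO1 | intermediate
3 | [6-bromo-2-fluoro-3-(oxan-2-yloxy)phenyl]lithium (not isolated) | [Li]c1c(F)c(OC2CCCCO2)ccc1Br | intermediate
4 | 6-bromo-2-fluoro-3-(oxan-2-yloxy)benzaldehyde | O=Cc1c(F)c(OC2CCCCO2)ccc1Br | intermediate
5 | (R)-(−)-linalool, (3R)-3,7-dimethylocta-1,6-dien-3-ol | CC(C)=CCC[C@](C)(C=C)O | starting material
6 | potassium (3R)-3,7-dimethylocta-1,6-dien-3-olate (not isolated) | CC(C)=CCC[C@](C)(C=C)[O-].[K+] | intermediate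
7 | 6-bromo-2-{[(3R)-3,7-dimethylocta-1,6-dien-3-yl]oxy}-3-(oxan-2-yloxy)benzaldehyde | CC(C)=CCC[C@](C)(C=C)Oc1c(C=O)c(Br)ccc1OC1CCCCO1 | intermediate
8 | (3R)-3-[3-bromo-2-ethenyl-6-(oxan-2-yloxy)phenoxy]-3,7-dimethylocta-1,6-diene | CC(C)=CCC[C@](C)(C=C)Oc1c(C=C)c(Br)ccc1OC1CCCCO1 | intermediate
9 | 2-{(3R)-3-[3-bromo-2-ethenyl-6-(oxan-2-yloxy)phenoxy]-3-methylpent-4-en-1-yl}-3,3-dimethyloxirane (oxirane CH uncontrolled) | CC1(C)OC1CC[C@](C)(C=C)Oc1c(C=C)c(Br)ccc1OC1CCCCO1 | intermediate
10 | (6R)-6-[3-bromo-2-ethenyl-6-(oxan-2-yloxy)phenoxy]-2,6-dimethyl-3-(phenylselanyl)oct-7-en-2-ol (not isolated) | CC(C)(O)C([Se]c1ccccc1)CC[C@](C)(C=C)Oc1c(C=C)c(Br)ccc1OC1CCCCO1 | intermediate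
11 | (6R)-3-(benzeneseleninyl)-6-[3-bromo-2-ethenyl-6-(oxan-2-yloxy)phenoxy]-2,6-dimethyloct-7-en-2-ol (not isolated) | CC(C)(O)C([Se](=O)c1ccccc1)CC[C@](C)(C=C)Oc1c(C=C)c(Br)ccc1OC1CCCCO1 | intermediate
12 | (3E,6R)-6-[3-bromo-2-ethenyl-6-(oxan-2-yloxy)phenoxy]-2,6-dimethylocta-3,7-dien-2-ol | CC(C)(O)/C=C/C[C@](C)(C=C)Oc1c(C=C)c(Br)ccc1OC1CCCCO1 | intermediate
13 | (3E)-5-[(2R)-5-bromo-2-methyl-8-(oxan-2-yloxy)-2H-chromen-2-yl]-2-methylpent-3-en-2-ol | CC(C)(O)/C=C/C[C@]1(C)C=Cc2c(Br)ccc(OC3CCCCO3)c2O1 | intermediate
14 | methyl 2,4-dihydroxybenzoate | COC(=O)c1ccc(O)cc1O | starting material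
15 | methyl 2,4-bis(oxan-2-yloxy)benzoate | COC(=O)c1ccc(OC2CCCCO2)cc1OC1CCCCO1 | intermediate
16 | 1-[2,4-bis(oxan-2-yloxy)phenyl]cyclopropan-1-ol | OC1(c2ccc(OC3CCCCO3)cc2OC2CCCCO2)CC1 | intermediate
17 | 1-[2,4-bis(oxan-2-yloxy)phenyl]-3-{(2R)-2-[(2E)-4-hydroxy-4-methylpent-2-en-1-yl]-2-methyl-8-(oxan-2-yloxy)-2H-chromen-5-yl}propan-1-one | CC(C)(O)/C=C/C[C@]1(C)C=Cc2c(CCC(=O)c3ccc(OC4CCCCO4)cc3OC3CCCCO3)ccc(OC3CCCCO3)c2O1 | intermediate
18 | 1-(2,4-dihydroxyphenyl)-3-{(2R)-8-hydroxy-2-[(2E)-4-hydroxy-4-methylpent-2-en-1-yl]-2-methyl-2H-chromen-5-yl}propan-1-one | CC(C)(O)/C=C/C[C@]1(C)C=Cc2c(CCC(=O)c3ccc(O)cc3O)ccc(O)c2O1 | target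

**Totals**
Total step count: 11. Longest linear sequence: 9 steps (steps 1–7, 10, 11); steps 8–9 form the second branch.

**Steps most likely to fail**

Step 3. The hindered tertiary alkoxide may add to the formyl group, or take part in hydride transfer between aldehyde molecules, faster than it substitutes the fluoride that is flanked on both sides. Slow substitution would also leave time for decomposition. The fallback changes the activating group and sets out from 4. The aldehyde is converted with iodine and aqueous ammonia in THF into 6-bromo-2-fluoro-3-(oxan-2-yloxy)benzonitrile F1, whose nitrile activates the fluoride without offering an electrophilic carbonyl. Potassium linaloolate 6 is then expected to give 6-bromo-2-{[(3R)-3,7-dimethylocta-1,6-dien-3-yl]oxy}-3-(oxan-2-yloxy)benzonitrile F2. Partial reduction with DIBAL-H in toluene at −78 °C and hydrolysis of the aldimine with aqueous Rochelle salt returns the route at 7.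

Step 10. Three processes threaten this step:
- β-hydride elimination of the palladium homoenolate, with debromination of the chromene;
- sluggish oxidative addition into the electron-rich, ortho-substituted bromide;
- erosion of configuration at C2 by reversible opening of the pyran ring on prolonged heating, or by palladium ionising the allylic C2–O1 bond.

The fallback reverses the polarity, avoids palladium and heat on the chromene, and sets out from 13 and 16. Deprotonation and bromine–lithium exchange on 13 with n-BuLi (2.1 equiv, THF, −78 °C), then 2-isopropoxy-4,4,5,5-tetramethyl-1,3,2-dioxaborolane, should give (3E)-2-methyl-5-[(2R)-2-methyl-8-(oxan-2-yloxy)-5-(4,4,5,5-tetramethyl-1,3,2-dioxaborolan-2-yl)-2H-chromen-2-yl]pent-3-en-2-ol F3. Cyclopropanol 16 is opened with N-bromosuccinimide to 1-[2,4-bis(oxan-2-yloxy)phenyl]-3-bromopropan-1-one F4, and triethylamine eliminates HBr to give 1-[2,4-bis(oxan-2-yloxy)phenyl]prop-2-en-1-one F5. Rhodium-catalysed 1,4-addition of F3 to F5 ([Rh(cod)OH]2, dioxane–water, rt) forms the same C5–CH2 bond and returns the route at 17.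

Step 6. The soft selenolate may also displace the tertiary allylic aryl ether in an SN2′ sense. Perseleninic acid formed from the excess peroxide may epoxidise alkenes during the elimination. The fallback replaces steps 5 and 6 by an ene oxidation and sets out from 8. Sensitised photo-oxygenation (O2, tetraphenylporphyrin, visible light, CH2Cl2, 0 °C; Schenck ene reaction) should attack only the trisubstituted alkene. It is expected to give (3E,6R)-6-[3-bromo-2-ethenyl-6-(oxan-2-yloxy)phenoxy]-2,6-dimethylocta-3,7-dien-2-yl hydroperoxide F6. The regioisomeric secondary hydroperoxide is expected alongside it and is removed by chromatography after reduction. Triphenylphosphine reduces F6 to the alcohol, which returns the route at 12.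

**Further compounds**
F1 | step 3 | 6-bromo-2-fluoro-3-(oxan-2-yloxy)benzonitrile | N#Cc1c(F)c(OC2CCCCO2)ccc1Br
F2 | step 3 | 6-bromo-2-{[(3R)-3,7-dimethylocta-1,6-dien-3-yl]oxy}-3-(oxan-2-yloxy)benzonitrile | CC(C)=CCC[C@](C)(C=C)Oc1c(C#N)c(Br)ccc1OC1CCCCO1
F3 | step 10 | (3E)-2-methyl-5-[(2R)-2-methyl-8-(oxan-2-yloxy)-5-(4,4,5,5-tetramethyl-1,3,2-dioxaborolan-2-yl)-2H-chromen-2-yl]pent-3-en-2-ol | CC(C)(O)/C=C/C[C@]1(C)C=Cc2c(B3OC(C)(C)C(C)(C)O3)ccc(OC3CCCCO3)c2O1
F4 | step 10 | 1-[2,4-bis(oxan-2-yloxy)phenyl]-3-bromopropan-1-one | O=C(CCBr)c1ccc(OC2CCCCO2)cc1OC1CCCCO1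
F5 | step 10 | 1-[2,4-bis(oxan-2-yloxy)phenyl]prop-2-en-1-one | C=CC(=O)c1ccc(OC2CCCCO2)cc1OC1CCCCO1
F6 | step 6 | (3E,6R)-6-[3-bromo-2-ethenyl-6-(oxan-2-yloxy)phenoxy]-2,6-dimethylocta-3,7-dien-2-yl hydroperoxide | CC(C)(OO)/C=C/C[C@](C)(C=C)Oc1c(C=C)c(Br)ccc1OC1CCCCO1
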